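## Analysis of the target

The target 11 is a flavonol, that is a 4H-chromen-4-one in which benzo ring A is fused to the 4-pyranone ring C, with a 2-methoxyphenyl group (ring B) on C2 and a free hydroxyl on C3. Ring A is fully substituted, with methoxy groups on C5 and C7, methyl groups on C6 and C8 and the fusion carbons C4a and C8a, so that three oxygens (O1, 5-OMe, 7-OMe) alternate with three carbon substituents in a phloroglucinol pattern. There is no stereocentre, and the C2–C1′ axis carries only one ortho substituent on ring B and rotates freely, so nothing stereochemical has to be set. The sensitive parts are the 3-hydroxy-4-pyranone, an acidic and metal-chelating enol whose anion is degraded in air, and the 5-methoxy group peri to the carbonyl, which Lewis acids cleave easily. The synthesis is hard for two reasons: the three phloroglucinol oxygens must be told apart (one becomes O1, two stay methyl ethers) on a ring that also needs two C-methyl groups, and ring C must be closed with the C3 oxygen in place. The classical oxidative cyclisation of 2′-hydroxychalcones is a poor way to do the latter, because a substituent on C5 diverts it towards aurones. The strategy rests on two features: C4 on C4a and O1 on C8a are ortho neighbours on ring A, which is the pattern of a salicylaldehyde, and the remaining C2–C3 unit, with ring B on C2 and an oxygen on C3, has the connectivity and the oxidation level of an aryl ynol ether.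

## Retrosynthetic reasoning

11 to 10 (O–Si). The C3 hydroxyl is carried through the ring-forming step as its triisopropylsilyl ether 10. The silyl group is not an added protecting group; it is the form in which the C3 oxygen enters the molecule. The forward step is a buffered fluoride desilylation.

10 to 5 + 9 (C3–C4 and O1–C2). Ring C is the only ring not present in a purchasable fragment, and cutting these two bonds takes it apart into salicylaldehyde 5 and siloxyalkyne 9. The cut is made here because both fragments already hold the final oxidation level: the formyl carbon becomes the C4 ketone once its C–H bond is replaced by C–C, and the alkyne supplies C2=C3 with the oxygen on C3. No redox adjustment follows. A cut at C2–C3 (the chalcone logic) is avoided because the C5 substituent favours aurone formation in the oxidative closure. The forward reaction must cleave the formyl C–H bond under direction by the neighbouring phenoxide, insert the alkyne so that the acyl carbon meets the oxygen-bearing carbon, close O1–C2 and reoxidise the metal, all without destroying the acid-sensitive ynol ether.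

5 to 3 (two O–CH3 bonds). The two methyl ethers of 5 are disconnected to the triphenol 3. The hydroxyl that must stay free is the one hydrogen-bonded to the formyl group, so the distinction among the three oxygens comes from the substrate. The mono-ether 4 lies on the way.

3 to 1 (two C–CH3 bonds). The ring methyl groups are disconnected to the phloroglucinol aldehyde 1. Its two unsubstituted ring positions are equivalent and are the only ones available, so no regiochemical question arises. The forward reaction only has to stop after two C-methylations, passing through 2.

9 to 6 (O–Si and the alkyne). The silyl ynol ether 9 is disconnected at O–Si to ynolate 8. This comes from the aryl ester 6 by one-carbon homologation through the dibromo enolate 7 and a 1,2-aryl shift. The ester carbon becomes C3 and the inserted carbon becomes C2. A bulky silyl electrophile is needed so that 8 is silylated on oxygen.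

## Alternatives that were turned down

Alternative 1: aryne insertion into a carboxylic acid. Disconnection: C4a–C4 and C8a–O1, both at ring A, so that ring A is an aryne and C4 with O1 is a carboxylic acid. Forward key step: CsF would release the aryne from 3,5-dimethoxy-2,4-dimethyl-6-(trimethylsilyl)phenyl trifluoromethanesulfonate A2. The carboxylate of (Z)-2-(benzyloxy)-3-(2-methoxyphenyl)prop-2-enoic acid A3 adds through oxygen at C8a, and the aryl anion at C4a attacks the acyl carbon. The net insertion into the acyl C–O bond gives (Z)-2-(benzyloxy)-1-(2-hydroxy-4,6-dimethoxy-3,5-dimethylphenyl)-3-(2-methoxyphenyl)prop-2-en-1-one A1. Conjugate addition of the phenol of A1, dehydrogenation and hydrogenolysis of the benzyl ether would follow and lead to 11.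
- For: This is an established reaction type and needs no transition metal and no acid-labile partner. The C5 methoxy group polarises the aryne so that the nucleophile should attack the distal carbon C8a, which is the required sense. The oxygen on C8a arrives already distinguished from the two methyl ethers. On precedent and on differentiation of the ring A oxygens it is stronger than the chosen route.
- Against: A2 is a hexasubstituted benzene with adjacent silyl and triflate groups. It would have to be built from 3,5-dimethoxy-2,4-dimethylphenol A4, itself not a stock compound, by ortho-bromination, O-silylation, halogen–metal exchange with silyl migration and triflation. The aryne is flanked on both sides, and the C8 methyl hinders the electronically preferred attack at C8a. The hindered aryl anion must reach the carbonyl through a four-membered transition state in competition with simple protonation, which ends in O-arylation. A3 needs steps of its own, and A1 is still three steps from 11.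
- Comparison: The count runs well over ten steps against five, and the key step gives an open-chain ketone, not ring C. The chosen route accepts an untested alkyne partner in exchange for forming ring C at its final oxidation level in one operation.

Alternative 2: Danheiser benzannulation for ring A. Disconnection: ring A itself, at C8–C8a, C6–C7 and C4a–C8a. Forward key step: 3-methoxy-2-methylcyclobut-2-en-1-one A5 is heated with 1-methoxyprop-1-yne A6. The vinylketene from A5 adds to the alkyne A6 by [2+2] cycloaddition, and 4π opening followed by 6π closure gives 3,5-dimethoxy-2,4-dimethylphenol A4.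
- For: Every substituent of ring A is placed by the connectivity of the two components. The single free hydroxyl of A4 (the future O1) is distinguished from the methyl ethers from the start. No stoichiometry-controlled C-methylation and no selective O-methylation are needed, so on ring A selectivity it is stronger than steps 1 and 2 of the chosen route.
- Against: It constructs the ring that can be bought, since the oxygen pattern of ring A is already present in 1. A5 and A6 are not stock compounds, and A6 is a volatile ynol ether. The key step forms no bond of ring C: A4 must still be formylated, which gives 5 of the present route, and ring C is then still to be made.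
- Comparison: This is an entry into 5 that is longer by three or four steps and leaves the C2–C3–O problem untouched. The chosen route spends its single uncertain step on ring C.

Alternative 3: pinacol closure of ring C. Disconnection: C3–C4, with both carbons as aldehydes and O1–C2 made beforehand as an aryl alkyl ether. Forward key step: SmI2 (samarium diiodide, divalent samarium) would reduce racemic 4,6-dimethoxy-2-[1-(2-methoxyphenyl)-2-oxoethoxy]-3,5-dimethylbenzaldehyde A7 to two ketyls. These couple to 5,7-dimethoxy-2-(2-methoxyphenyl)-6,8-dimethylchromane-3,4-diol A8, a racemic mixture of diastereomers. Oxidation of both carbinols of A8 and tautomerisation would then give 11.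
- For: Ketyl coupling to six-membered rings is well known. The two carbons are tethered, so there is no regiochemical question, and on this point it is stronger than the chosen route, whose insertion orientation is open. The three stereocentres of A8 need no control because all are erased.
- Against: A7 carries an aryloxy group on the carbon next to the aliphatic aldehyde. Single-electron reduction of such a carbonyl expels the neighbouring heteroatom substituent, and a phenoxide is a good leaving group, so cleavage of O1–C2 competes directly with C–C coupling. A7 is also strongly enolisable and hard to make and keep. Its preparation requires O-alkylation of the hindered phenol of 5 and an ester-to-aldehyde adjustment beside an aromatic aldehyde. Two carbonyls are reduced only to be oxidised again.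
- Comparison: About eight steps with a redox detour, against five steps with none.

Key step: step 4

## Route

Step 1
Reactants: 1 2,4,6-trihydroxybenzaldehyde
Product: 3 2,4,6-trihydroxy-3,5-dimethylbenzaldehyde, via 2,4,6-trihydroxy-3-methylbenzaldehyde 2 (not isolated)
Conditions: MeI (2.1 equiv), NaOMe (3 equiv), MeOH, 0 °C → rt
Reagents that add atoms: iodomethane, CI
Why: Nuclear C-methylation of an acylphloroglucinol polyanion, which reacts with the soft electrophile at carbon in a protic solvent; the two free ring positions are equivalent, and limiting the methyl iodide should stop the reaction before geminal dimethylation.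

Step 2
Reactants: 3 2,4,6-trihydroxy-3,5-dimethylbenzaldehyde
Product: 5 2-hydroxy-4,6-dimethoxy-3,5-dimethylbenzaldehyde, via 2,6-dihydroxy-4-methoxy-3,5-dimethylbenzaldehyde 4 (not isolated)
Conditions: Me2SO4 (2.05 equiv), K2CO3, acetone, reflux
Reagents that add atoms: dimethyl sulfate, COS(=O)(=O)OC
Why: Chelation-controlled Williamson O-methylation: the 4-OH, which is not hydrogen-bonded, reacts first and then one of the two equivalent ortho hydroxyls; the last hydroxyl is locked in a hydrogen bond to the formyl oxygen and should remain free with two equivalents of the hard methylating agent.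

Step 3
Reactants: 6 methyl 2-methoxybenzoate
Product: 9 triisopropyl{[(2-methoxyphenyl)ethynyl]oxy}silane, via lithium 2,2-dibromo-1-(2-methoxyphenyl)ethenolate 7 (not isolated), via lithium (2-methoxyphenyl)ethynolate 8 (not isolated)
Conditions: CH2Br2, LiTMP, THF, −78 °C; then 6; LiHMDS; n-BuLi, −78 °C → rt; TIPSOTf, −78 → 0 °C; filtration through Et3N-deactivated silica
Reagents that add atoms: dibromomethane, BrCBr; triisopropylsilyl trifluoromethanesulfonate, CC(C)[Si](OS(=O)(=O)C(F)(F)F)(C(C)C)C(C)C
Why: Kowalski ester homologation stopped at the ynolate: LiCHBr2 adds to the ester, the dibromo enolate 7 undergoes bromine–lithium exchange, and a 1,2-aryl shift of the carbenoid gives ynolate 8. Bulky silyl electrophiles silylate ynolates on oxygen, so the silyl ynol ether 9 should result.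

Step 4
Reactants: 5 2-hydroxy-4,6-dimethoxy-3,5-dimethylbenzaldehyde; 9 triisopropyl{[(2-methoxyphenyl)ethynyl]oxy}silane
Product: 10 5,7-dimethoxy-2-(2-methoxyphenyl)-6,8-dimethyl-3-[(triisopropylsilyl)oxy]-4H-chromen-4-one
Conditions: [Cp*RhCl2]2 (2.5 mol %), Cu(OAc)2 (anhydrous, 2.2 equiv), Na2CO3 (2.2 equiv), 4 Å MS, DCE, 80 °C, 9 (1.5 equiv) added slowly
Reagents that add atoms: none
Why: Proposed new method: the phenoxide of 5 binds the Cp*Rh fragment (trivalent rhodium) and acetate-assisted cleavage of the formyl C–H bond should give a five-membered acyl rhodacycle; migratory insertion of alkyne 9 into the rhodium–acyl bond then makes C3–C4 and a seven-membered rhodacycle, from which C–O reductive elimination makes O1–C2, and the monovalent rhodium released is reoxidised to trivalent rhodium by Cu(OAc)2 (divalent copper). The closest known reaction type is the oxidative annulation of salicylaldehydes with internal diaryl or dialkyl alkynes to chromones under catalysis by trivalent rhodium with Cu(OAc)2 as oxidant; a silyl ynol ether has not been shown as the alkyne partner. Ring C, the only ring formed, is six-membered and is closed by this formal [4+2] oxidative annulation, the ring-closing event being reductive elimination at rhodium and not an ionic cyclisation. No stereocentre is formed. The step needs one orientation of insertion, acyl carbon to the oxygen-bearing alkyne carbon and rhodium to the aryl-bearing one: the siloxy oxygen makes the aryl-bearing carbon the electron-rich terminus that binds the electrophilic metal and the oxygen-bearing carbon the ketene-like acceptor of the migrating acyl group, and the usual preference of an aryl-substituted alkyne carbon for the position next to rhodium is expected to act in the same direction. Chemoselectivity for the aldehyde C–H bond is secured by the substrate, since ring A of 5 carries no aromatic hydrogen. The acid-labile siloxyalkyne is protected by the bulky triisopropylsilyl group, anhydrous Cu(OAc)2, molecular sieves, Na2CO3 as scavenger of the acetic acid released, and slow addition of 9.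

Step 5
Reactants: 10 5,7-dimethoxy-2-(2-methoxyphenyl)-6,8-dimethyl-3-[(triisopropylsilyl)oxy]-4H-chromen-4-one
Product: 11 3-hydroxy-5,7-dimethoxy-2-(2-methoxyphenyl)-6,8-dimethyl-4H-chromen-4-one
Conditions: TBAF, AcOH, THF, 0 °C
Reagents that add atoms: none
Why: Fluoride-induced cleavage of the O–Si bond of an enol silyl ether; the acetic acid buffer protonates the flavonolate at once and keeps the 3-hydroxy-4-pyranone out of its air-sensitive anionic form, and the methyl ethers are untouched.

## Compound list

1 | 2,4,6-trihydroxybenzaldehyde | O=Cc1c(O)cc(O)cc1O | starting material
2 | 2,4,6-trihydroxy-3-methylbenzaldehyde | O=Cc1c(O)c(C)c(O)cc1O | intermediate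
3 | 2,4,6-trihydroxy-3,5-dimethylbenzaldehyde | O=Cc1c(O)c(C)c(O)c(C)c1O | intermediate
4 | 2,6-dihydroxy-4-methoxy-3,5-dimethylbenzaldehyde | O=Cc1c(O)c(C)c(OC)c(C)c1O | intermediate
5 | 2-hydroxy-4,6-dimethoxy-3,5-dimethylbenzaldehyde | O=Cc1c(O)c(C)c(OC)c(C)c1OC | intermediate
6 | methyl 2-methoxybenzoate | COC(=O)c1ccccc1OC | starting material
7 | lithium 2,2-dibromo-1-(2-methoxyphenyl)ethenolate | [Li+].[O-]C(=C(Br)Br)c1ccccc1OC | intermediate
8 | lithium (2-methoxyphenyl)ethynolate | [Li+].[O-]C#Cc1ccccc1OC | intermediate
9 | triisopropyl{[(2-methoxyphenyl)ethynyl]oxy}silane | COc1ccccc1C#CO[Si](C(C)C)(C(C)C)C(C)C | intermediate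
10 | 5,7-dimethoxy-2-(2-methoxyphenyl)-6,8-dimethyl-3-[(triisopropylsilyl)oxy]-4H-chromen-4-one | COc1ccccc1-c1oc2c(C)c(OC)c(C)c(OC)c2c(=O)c1O[Si](C(C)C)(C(C)C)C(C)C | intermediate
11 | 3-hydroxy-5,7-dimethoxy-2-(2-methoxyphenyl)-6,8-dimethyl-4H-chromen-4-one | COc1ccccc1-c1oc2c(C)c(OC)c(C)c(OC)c2c(=O)c1O | target

Total step count: 5.

Longest linear sequence: 4 steps (1 → 3 → 5 → 10 → 11, that is steps 1, 2, 4 and 5). The second branch (6 → 9) is step 3 and joins at step 4.

Least certain steps, the riskiest first:

The key step, step 4, is the only step beyond known chemistry. Several processes may defeat it: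
- protonation of the ynol ether by the phenol of 5 or by the acetic acid released, or its activation by Lewis-acidic copper, before it reaches rhodium;
- insertion in the reversed orientation;
- decarbonylation of the acyl rhodium intermediate;
- protonation of the vinyl–rhodium intermediate before C–O reductive elimination, which amounts to hydroacylation;
- slow C–H cleavage at an aldehyde flanked by two ortho substituents.

The fallback for step 4 uses known chemistry only, sets out from 5 and comes back to the route at 11. An excess of lithium (2-methoxyphenyl)ethynide F2, made from commercial 1-ethynyl-2-methoxybenzene F1 and n-BuLi in THF, is added to aldehyde 5. This should give racemic 2-[1-hydroxy-3-(2-methoxyphenyl)prop-2-yn-1-yl]-3,5-dimethoxy-4,6-dimethylphenol F3. MnO2 in CH2Cl2 oxidises F3 to 1-(2-hydroxy-4,6-dimethoxy-3,5-dimethylphenyl)-3-(2-methoxyphenyl)prop-2-yn-1-one F4. Et2NH in EtOH adds to the ynone F4, and the enaminone closes ring C in the 6-endo sense to 5,7-dimethoxy-2-(2-methoxyphenyl)-6,8-dimethyl-4H-chromen-4-one F5. Dimethyldioxirane in acetone epoxidises C2=C3 of F5 to racemic 4,6-dimethoxy-1a-(2-methoxyphenyl)-3,5-dimethyl-1a,7a-dihydro-7H-oxireno[2,3-b]chromen-7-one F6, and catalytic p-TsOH isomerises F6 to 11.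

In step 1, methylation may run past the dimethyl stage to a dearomatised geminal dimethyl compound, or occur partly on oxygen, because the product anion is at least as nucleophilic as the starting anion. The fallback for step 1 sets out from 1 and comes back at 5, with the order of events reversed. Chelation-controlled O-methylation of 1 (Me2SO4, K2CO3, acetone) gives 2-hydroxy-4,6-dimethoxybenzaldehyde F7. NBS (2.1 equiv, MeCN) brominates the only two free positions of F7 to give 3,5-dibromo-2-hydroxy-4,6-dimethoxybenzaldehyde F8. Double Suzuki–Miyaura methylation of F8 (trimethylboroxine, Pd(OAc)2, SPhos, K3PO4, dioxane/H2O, 100 °C) then gives 5.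

In step 3, addition of the carbenoid to the ortho-substituted ester may be incomplete, and the ynol ether may hydrolyse or rearrange to a silylketene during isolation. The fallback for step 3 sets out from 6 and comes back to the route at ynolate 8, and so at 9. i-Bu2AlH (CH2Cl2, −78 °C) reduces 6 to 2-methoxybenzaldehyde F9. Ohira–Bestmann homologation of F9 (dimethyl (1-diazo-2-oxopropyl)phosphonate, K2CO3, MeOH) gives 1-ethynyl-2-methoxybenzene F1, and n-BuLi converts F1 into lithium (2-methoxyphenyl)ethynide F2. Lithium tert-butyl peroxide (from t-BuOOH and LiHMDS, THF, −78 → 0 °C) oxidises F2 to ynolate 8, which is silylated with TIPSOTf as in step 3.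

In step 2, loss of selectivity would lead to methylation of all three hydroxyls, and the electron-rich nucleus may again be alkylated at carbon. The fallback for step 2 sets out from 3 and comes back at 5. Exhaustive methylation of 3 (MeI, K2CO3, DMF) gives 2,4,6-trimethoxy-3,5-dimethylbenzaldehyde F10. BCl3 (CH2Cl2, −78 → 0 °C) then removes one ortho methyl group of F10 through the boron chelate with the formyl oxygen and stops there, giving 5.

## Further compounds

F1 | step 4 | 1-ethynyl-2-methoxybenzene | C#Cc1ccccc1OC
F2 | step 4 | lithium (2-methoxyphenyl)ethynide | [Li+].[C-]#Cc1ccccc1OC
F3 | step 4 | 2-[1-hydroxy-3-(2-methoxyphenyl)prop-2-yn-1-yl]-3,5-dimethoxy-4,6-dimethylphenol (racemic) | COc1ccccc1C#CC(O)c1c(O)c(C)c(OC)c(C)c1OC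
F4 | step 4 | 1-(2-hydroxy-4,6-dimethoxy-3,5-dimethylphenyl)-3-(2-methoxyphenyl)prop-2-yn-1-one | COc1ccccc1C#CC(=O)c1c(O)c(C)c(OC)c(C)c1OC
F5 | step 4 | 5,7-dimethoxy-2-(2-methoxyphenyl)-6,8-dimethyl-4H-chromen-4-one | COc1ccccc1-c1cc(=O)c2c(OC)c(C)c(OC)c(C)c2o1
F6 | step 4 | 4,6-dimethoxy-1a-(2-methoxyphenyl)-3,5-dimethyl-1a,7a-dihydro-7H-oxireno[2,3-b]chromen-7-one (racemic) | COc1ccccc1C12OC1C(=O)c1c(OC)c(C)c(OC)c(C)c1O2
F7 | step 1 | 2-hydroxy-4,6-dimethoxybenzaldehyde | COc1cc(OC)c(C=O)c(O)c1
F8 | step 1 | 3,5-dibromo-2-hydroxy-4,6-dimethoxybenzaldehyde | COc1c(Br)c(OC)c(C=O)c(O)c1Br
F9 | step 3 | 2-methoxybenzaldehyde | COc1ccccc1C=O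
F10 | step 2 | 2,4,6-trimethoxy-3,5-dimethylbenzaldehyde | COc1c(C)c(OC)c(C=O)c(OC)c1C
A1 | alternative 1 | (Z)-2-(benzyloxy)-1-(2-hydroxy-4,6-dimethoxy-3,5-dimethylphenyl)-3-(2-methoxyphenyl)prop-2-en-1-one | COc1ccccc1/C=C(\OCc1ccccc1)C(=O)c1c(O)c(C)c(OC)c(C)c1OC
A2 | alternative 1 | 3,5-dimethoxy-2,4-dimethyl-6-(trimethylsilyl)phenyl trifluoromethanesulfonate | COc1c(C)c(OC)c(C)c(OS(=O)(=O)C(F)(F)F)c1[Si](C)(C)C
A3 | alternative 1 | (Z)-2-(benzyloxy)-3-(2-methoxyphenyl)prop-2-enoic acid | COc1ccccc1/C=C(\OCc1ccccc1)C(=O)O
A4 | alternative 2 | 3,5-dimethoxy-2,4-dimethylphenol | Oc1cc(OC)c(C)c(OC)c1C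
A5 | alternative 2 | 3-methoxy-2-methylcyclobut-2-en-1-one | COC1=C(C)C(=O)C1
A6 | alternative 2 | 1-methoxyprop-1-yne | COC#CC
A7 | alternative 3 | 4,6-dimethoxy-2-[1-(2-methoxyphenyl)-2-oxoethoxy]-3,5-dimethylbenzaldehyde (racemic) | COc1ccccc1C(C=O)Oc1c(C)c(OC)c(C)c(OC)c1C=O
A8 | alternative 3 | 5,7-dimethoxy-2-(2-methoxyphenyl)-6,8-dimethylchromane-3,4-diol (racemic, mixture of diastereomers) | COc1ccccc1C1Oc2c(C)c(OC)c(C)c(OC)c2C(O)C1O
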